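The plan cuts ring A of the eudesmane core at C1–C2 and C5–C10. This opens both carbocycles to an open-chain 1,7,9-decatriene. One thermal intramolecular Diels–Alder reaction joins an (E)-2-methylalkenyl boronate (C10=C1–B) to the (E)-3-methyldienyl unit C2=C3–C4=C5. It closes rings A and B together and sets C1, C5 and the quaternary C10. The step exploits the contiguous C1(O)–C10(CH3)–C5(H) edge of ring A. Boron is the latent 1β-hydroxyl, the angular methyl sits on the dienophile, and the surviving C3=C4 alkene is the latent 4α-carbinol. The precursor carries only the all-syn C6–C7–C8 triad, built by aldol and propargylation chemistry.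

Key step: step 10

Remark: eudesmane numbering is used for all intermediates (decalin C1–C10, C14 on C10, C15 on C4, side chain C11–C13 on C7); β is the face of the C10 methyl group and α is the opposite face.

Step 1
Reactants: 1 (2E)-3-methylpent-2-en-4-yn-1-ol
Product: 2 (2E)-3-methylpenta-2,4-dien-1-ol
Conditions: H2 (1 atm), Pd/CaCO3 poisoned with Pb(OAc)2, quinoline, EtOAc, 0 °C, stopped at 1 equiv H2
Reagents that add atoms: none
Why: Lindlar-type semihydrogenation stops at the alkene on the poisoned palladium surface, so the terminal alkyne should become the vinyl group while the E-trisubstituted alkene is left as it is.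

Step 2
Reactants: 2 (2E)-3-methylpenta-2,4-dien-1-ol
Product: 3 (2E)-3-methylpenta-2,4-dienal
Conditions: MnO2, CH2Cl2, rt
Reagents that add atoms: none
Why: Activated MnO2 oxidises allylic alcohols selectively (allylic alcohol oxidation) and should give the E-dienal without isomerisation.

Step 3
Reactants: 4 (4S)-4-benzyl-1,3-oxazolidin-2-one; 5 3-methylbut-2-enoyl chloride
Product: 6 (4S)-4-benzyl-3-(3-methylbut-2-enoyl)-1,3-oxazolidin-2-one
Conditions: n-BuLi, THF, −78 °C; then 5, −78 → 0 °C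
Reagents that add atoms: none
Why: N-Acylation of the lithiated oxazolidinone with the acid chloride is the standard entry to Evans imides and creates no stereocentre.

Step 4
Reactants: 6 (4S)-4-benzyl-3-(3-methylbut-2-enoyl)-1,3-oxazolidin-2-one; 3 (2E)-3-methylpenta-2,4-dienal
Product: 8 (4S)-4-benzyl-3-[(2S,3R,4E)-3-hydroxy-5-methyl-2-(prop-1-en-2-yl)hepta-4,6-dienoyl]-1,3-oxazolidin-2-one, via boron dienolate 7 (not isolated)
Conditions: n-Bu2BOTf, Et3N, CH2Cl2, −78 → 0 °C; 3, −78 → −20 °C; H2O2, pH 7 buffer, MeOH, 0 °C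
Reagents that add atoms: none
Why: Soft γ-deprotonation gives the (Z)-boron dienolate, which reacts at its α-carbon through a closed Zimmerman–Traxler chair on the face away from the benzyl group, so that the Evans syn-aldol reaction sets C6 (R) and C7 (S) and unveils the isopropenyl group.

Step 5
Reactants: 8 (4S)-4-benzyl-3-[(2S,3R,4E)-3-hydroxy-5-methyl-2-(prop-1-en-2-yl)hepta-4,6-dienoyl]-1,3-oxazolidin-2-one
Product: 9 (2S,3R,4E)-3-hydroxy-N-methoxy-N,5-dimethyl-2-(prop-1-en-2-yl)hepta-4,6-dienamide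
Conditions: MeNH(OMe)·HCl, AlMe3, THF/CH2Cl2, −10 → 0 °C
Reagents that add atoms: N,O-dimethylhydroxylamine hydrochloride, CNOC.Cl
Why: Aluminium-amide transamidation (Weinreb amide synthesis) is assisted by the free β-hydroxyl, releases the auxiliary and leaves C6 and C7 untouched.

Step 6
Reactants: 9 (2S,3R,4E)-3-hydroxy-N-methoxy-N,5-dimethyl-2-(prop-1-en-2-yl)hepta-4,6-dienamide
Product: 10 (2S,3R,4E)-3-[(tert-butyldimethylsilyl)oxy]-N-methoxy-N,5-dimethyl-2-(prop-1-en-2-yl)hepta-4,6-dienamide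
Conditions: TBSOTf, 2,6-lutidine, CH2Cl2, −78 → 0 °C
Reagents that add atoms: tert-butyldimethylsilyl triflate, CC(C)(C)[Si](C)(C)OS(=O)(=O)C(F)(F)F
Why: Silylation with the triflate and a hindered base protects the dienylic 6-hydroxyl under non-ionising conditions and keeps it distinct from the later 8-hydroxyl.

Step 7
Reactants: 10 (2S,3R,4E)-3-[(tert-butyldimethylsilyl)oxy]-N-methoxy-N,5-dimethyl-2-(prop-1-en-2-yl)hepta-4,6-dienamide
Product: 11 (2S,3R,4E)-3-[(tert-butyldimethylsilyl)oxy]-5-methyl-2-(prop-1-en-2-yl)hepta-4,6-dienal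
Conditions: i-Bu2AlH, THF, −78 °C; aq. potassium sodium tartrate
Reagents that add atoms: none
Why: Reduction of a Weinreb amide with i-Bu2AlH stops at the aldehyde oxidation level because of chelation, and the cold, non-basic work-up should spare the C7 stereocentre.

Step 8
Reactants: 11 (2S,3R,4E)-3-[(tert-butyldimethylsilyl)oxy]-5-methyl-2-(prop-1-en-2-yl)hepta-4,6-dienal; 12 allenylboronic acid pinacol ester
Product: 13 (3E,5R,6R,7S)-5-[(tert-butyldimethylsilyl)oxy]-3-methyl-6-(prop-1-en-2-yl)deca-1,3-dien-9-yn-7-ol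
Conditions: 12 (1.5 equiv), (S)-TRIP phosphoric acid (10 mol %), 4 Å MS, toluene, −20 °C
Reagents that add atoms: none
Why: Brønsted-acid-catalysed propargylation with the allenyl boronate runs through a closed six-membered transition state in which the chiral phosphate directs Si-face attack, reinforced by the Felkin–Anh preference of the α-branched aldehyde, and so sets 8S (syn to C7).

Step 9
Reactants: 13 (3E,5R,6R,7S)-5-[(tert-butyldimethylsilyl)oxy]-3-methyl-6-(prop-1-en-2-yl)deca-1,3-dien-9-yn-7-ol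
Product: 15 (1E,4S,5R,6R,7E)-6-[(tert-butyldimethylsilyl)oxy]-2,8-dimethyl-5-(prop-1-en-2-yl)-1-(4,4,5,5-tetramethyl-1,3,2-dioxaborolan-2-yl)deca-1,7,9-trien-4-ol, via alkenylalane 14 (not isolated)
Conditions: AlMe3 (4 equiv), Cp2ZrCl2 (0.2 equiv), H2O (1.5 equiv), CH2Cl2, −23 °C; then MeOBpin, −23 °C → rt; aq. potassium sodium tartrate
Reagents that add atoms: trimethylaluminium, C[Al](C)C; 2-methoxy-4,4,5,5-tetramethyl-1,3,2-dioxaborolane, COB1OC(C)(C)C(C)(C)O1
Why: Zirconium-catalysed syn-methylalumination of the terminal alkyne (Negishi carboalumination) places methyl on C10 and aluminium on C1 cis to it, and alkenyl transfer from aluminium to the methoxyboronate retains this E geometry.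

Step 10
Reactants: 15 (1E,4S,5R,6R,7E)-6-[(tert-butyldimethylsilyl)oxy]-2,8-dimethyl-5-(prop-1-en-2-yl)-1-(4,4,5,5-tetramethyl-1,3,2-dioxaborolan-2-yl)deca-1,7,9-trien-4-ol
Product: 16 6α-[(tert-butyldimethylsilyl)oxy]-1β-(4,4,5,5-tetramethyl-1,3,2-dioxaborolan-2-yl)eudesma-3,11-dien-8α-ol (trans-decalin, 5α-H, 10β-CH3, 7β-isopropenyl)
Conditions: toluene (0.005 M), BHT (0.1 equiv), sealed tube, 180 °C
Reagents that add atoms: none
Why: Concerted, suprafacial [4+2] cycloaddition of the C2=C3–C4=C5 diene with the C10=C1 alkenyl boronate forms C1–C2 and C5–C10 in one event; the closest known reaction type is the thermal intramolecular Diels–Alder reaction of 1,7,9-decatrienyl boronates followed by C–B oxidation. Ring A is closed as the new cyclohexene by both new bonds, and ring B is closed in the fused (type 1) mode by the C5–C10 bond across the four-carbon tether C6–C9, which adopts a chair. C5 is controlled by C6: A1,3 strain with the C4 methyl holds C6–H in the diene plane, the silyloxy group points away, and the dienophile adds to the opposite face, an arrangement that also places the C6, C7 and C8 substituents equatorial. C10 and C1 follow from the E geometry (boron cis to the methyl group, hence 1β-boron beside the 10β-methyl) and from the transition state with the tether exo and methyl and boron endo, which gives the trans ring fusion. The step needs trans over cis fusion and reaction at the boronate alkene only; the former is favoured by secondary overlap of the vacant boron orbital with the diene and by the strain-free chair tether, the latter is secured because the isopropenyl group is only two atoms from the diene and cannot reach it. High dilution and BHT suppress intermolecular cycloaddition and polymerisation.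

Step 11
Reactants: 16 6α-[(tert-butyldimethylsilyl)oxy]-1β-(4,4,5,5-tetramethyl-1,3,2-dioxaborolan-2-yl)eudesma-3,11-dien-8α-ol
Product: 17 3α,4α-epoxy-6α-[(tert-butyldimethylsilyl)oxy]-1β-(4,4,5,5-tetramethyl-1,3,2-dioxaborolan-2-yl)eudesm-11-en-8α-ol
Conditions: mCPBA (1.05 equiv), NaHCO3, CH2Cl2, −20 → 0 °C
Reagents that add atoms: 3-chloroperoxybenzoic acid, O=C(OO)c1cccc(Cl)c1
Why: Prilezhaev epoxidation picks the more nucleophilic trisubstituted ring alkene over the 1,1-disubstituted isopropenyl group and attacks the α face because the 10β-methyl shields the β face, which sets C3 and C4.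

Step 12
Reactants: 17 3α,4α-epoxy-6α-[(tert-butyldimethylsilyl)oxy]-1β-(4,4,5,5-tetramethyl-1,3,2-dioxaborolan-2-yl)eudesm-11-en-8α-ol
Product: 18 6α-[(tert-butyldimethylsilyl)oxy]-1β-(4,4,5,5-tetramethyl-1,3,2-dioxaborolan-2-yl)eudesm-11-ene-4α,8α-diol
Conditions: LiEt3BH (5 equiv), THF, 0 → 60 °C; aq. NH4Cl (no oxidative work-up)
Reagents that add atoms: none
Why: Triethylborohydride opens the epoxide by SN2 attack at the less substituted C3 so that oxygen stays on C4 as the 4α-carbinol with the 4β-methyl, and the pinacol boronate should survive because no oxidative work-up is used.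

Step 13
Reactants: 18 6α-[(tert-butyldimethylsilyl)oxy]-1β-(4,4,5,5-tetramethyl-1,3,2-dioxaborolan-2-yl)eudesm-11-ene-4α,8α-diol
Product: 19 8α-acetoxy-6α-[(tert-butyldimethylsilyl)oxy]-1β-(4,4,5,5-tetramethyl-1,3,2-dioxaborolan-2-yl)eudesm-11-en-4α-ol
Conditions: Ac2O, pyridine, DMAP (cat.), CH2Cl2, 0 °C → rt
Reagents that add atoms: acetic anhydride, CC(=O)OC(C)=O
Why: Acylation discriminates by substitution, since the secondary 8-hydroxyl is esterified, the tertiary 4-hydroxyl is inert under these mild conditions, and O1 is still masked as boron.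

Step 14
Reactants: 19 8α-acetoxy-6α-[(tert-butyldimethylsilyl)oxy]-1β-(4,4,5,5-tetramethyl-1,3,2-dioxaborolan-2-yl)eudesm-11-en-4α-ol
Product: 20 8α-acetoxy-6α-[(tert-butyldimethylsilyl)oxy]eudesm-11-ene-1β,4α-diol
Conditions: NaBO3·4H2O, THF/H2O (1:1), rt
Reagents that add atoms: sodium perborate (NaBO3·4H2O), [Na+].[Na+].O[B-]1(O)OO[B-](O)(O)OO1
Why: Perborate oxidation of the C–B bond proceeds by 1,2-migration with retention, delivers the equatorial 1β-hydroxyl, and is mild enough for the acetate.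

Step 15
Reactants: 20 8α-acetoxy-6α-[(tert-butyldimethylsilyl)oxy]eudesm-11-ene-1β,4α-diol
Product: 21 8α-acetoxy-6α-[(tert-butyldimethylsilyl)oxy]eudesm-11(13)-ene-1β,4α,12-triol
Conditions: SeO2 (0.5 equiv), t-BuOOH (3 equiv), CH2Cl2, 0 °C → rt
Reagents that add atoms: tert-butyl hydroperoxide, CC(C)(C)OO; selenium dioxide, O=[Se]=O
Why: Riley allylic oxidation (ene reaction then [2,3]-shift) of the only remaining alkene functionalises the methyl group rather than the hindered C7 methine, and any over-oxidised enal is productive in the next step.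

Step 16
Reactants: 21 8α-acetoxy-6α-[(tert-butyldimethylsilyl)oxy]eudesm-11(13)-ene-1β,4α,12-triol
Product: 23 methyl 8α-acetoxy-6α-[(tert-butyldimethylsilyl)oxy]-1β,4α-dihydroxyeudesm-11(13)-en-12-oate, via enal 22 (not isolated)
Conditions: MnO2 (15 equiv), 1,4-dimethyl-1,2,4-triazolium iodide (10 mol %), DBU (20 mol %), MeOH/CH2Cl2, rt
Reagents that add atoms: methanol, CO
Why: MnO2 oxidises only the allylic alcohol, and carbene-catalysed oxidative esterification converts the resulting enal into the methyl ester in the same flask, leaving the unactivated 1-hydroxyl, the acetate and the silyl ether alone.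

Step 17
Reactants: 23 methyl 8α-acetoxy-6α-[(tert-butyldimethylsilyl)oxy]-1β,4α-dihydroxyeudesm-11(13)-en-12-oate
Product: 24 methyl 8α-acetoxy-1β,4α,6α-trihydroxyeudesm-11(13)-en-12-oate (CNP0272656.1)
Conditions: HF·pyridine, pyridine, THF, 0 °C → rt
Reagents that add atoms: none
Why: Fluoride-driven Si–O cleavage under buffered, weakly acidic conditions frees the 6α-hydroxyl without base, so that acetate migration, conjugate addition and lactonisation should be kept at bay.

Compound list
1 | (2E)-3-methylpent-2-en-4-yn-1-ol | C#C/C(C)=C/CO | starting material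
2 | (2E)-3-methylpenta-2,4-dien-1-ol | C=C/C(C)=C/CO | intermediate
3 | (2E)-3-methylpenta-2,4-dienal | C=C/C(C)=C/C=O | intermediate
4 | (4S)-4-benzyl-1,3-oxazolidin-2-one | O=C1N[C@@H](Cc2ccccc2)CO1 | starting material
5 | 3-methylbut-2-enoyl chloride | CC(C)=CC(=O)Cl | starting material
6 | (4S)-4-benzyl-3-(3-methylbut-2-enoyl)-1,3-oxazolidin-2-one | CC(C)=CC(=O)N1C(=O)OC[C@@H]1Cc2ccccc2 | intermediate
7 | (Z)-dibutylboron dienolate of 6 | C=C(C)/C=C(\OB(CCCC)CCCC)N1C(=O)OC[C@@H]1Cc2ccccc2 | intermediate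
8 | (4S)-4-benzyl-3-[(2S,3R,4E)-3-hydroxy-5-methyl-2-(prop-1-en-2-yl)hepta-4,6-dienoyl]-1,3-oxazolidin-2-one | C=C/C(C)=C/[C@@H](O)[C@H](C(C)=C)C(=O)N1C(=O)OC[C@@H]1Cc2ccccc2 | intermediate
9 | (2S,3R,4E)-3-hydroxy-N-methoxy-N,5-dimethyl-2-(prop-1-en-2-yl)hepta-4,6-dienamide | C=C/C(C)=C/[C@@H](O)[C@H](C(C)=C)C(=O)N(C)OC | intermediate
10 | (2S,3R,4E)-3-[(tert-butyldimethylsilyl)oxy]-N-methoxy-N,5-dimethyl-2-(prop-1-en-2-yl)hepta-4,6-dienamide | C=C/C(C)=C/[C@@H](O[Si](C)(C)C(C)(C)C)[C@H](C(C)=C)C(=O)N(C)OC | intermediate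
11 | (2S,3R,4E)-3-[(tert-butyldimethylsilyl)oxy]-5-methyl-2-(prop-1-en-2-yl)hepta-4,6-dienal | C=C/C(C)=C/[C@@H](O[Si](C)(C)C(C)(C)C)[C@H](C(C)=C)C=O | intermediate
12 | allenylboronic acid pinacol ester | C=C=CB1OC(C)(C)C(C)(C)O1 | starting material
13 | (3E,5R,6R,7S)-5-[(tert-butyldimethylsilyl)oxy]-3-methyl-6-(prop-1-en-2-yl)deca-1,3-dien-9-yn-7-ol | C=C/C(C)=C/[C@@H](O[Si](C)(C)C(C)(C)C)[C@H](C(C)=C)[C@@H](O)CC#C | intermediate
14 | (E)-alkenyl(dimethyl)alane of 13, 8-O-dimethylaluminium alkoxide | C=C/C(C)=C/[C@@H](O[Si](C)(C)C(C)(C)C)[C@H](C(C)=C)[C@@H](O[Al](C)C)C/C(C)=C/[Al](C)C | intermediate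
15 | (1E,4S,5R,6R,7E)-6-[(tert-butyldimethylsilyl)oxy]-2,8-dimethyl-5-(prop-1-en-2-yl)-1-(4,4,5,5-tetramethyl-1,3,2-dioxaborolan-2-yl)deca-1,7,9-trien-4-ol | C=C/C(C)=C/[C@@H](O[Si](C)(C)C(C)(C)C)[C@H](C(C)=C)[C@@H](O)C/C(C)=C/B1OC(C)(C)C(C)(C)O1 | intermediate
16 | 6α-[(tert-butyldimethylsilyl)oxy]-1β-(pinacolatoboryl)eudesma-3,11-dien-8α-ol | C=C(C)[C@H]1[C@H](O[Si](C)(C)C(C)(C)C)[C@@H]2[C@@](C)(C[C@@H]1O)[C@H](B3OC(C)(C)C(C)(C)O3)CC=C2C | intermediate
17 | 3α,4α-epoxy-6α-[(tert-butyldimethylsilyl)oxy]-1β-(pinacolatoboryl)eudesm-11-en-8α-ol | C=C(C)[C@H]1[C@H](O[Si](C)(C)C(C)(C)C)[C@@H]2[C@@](C)(C[C@@H]1O)[C@H](B4OC(C)(C)C(C)(C)O4)C[C@H]3O[C@@]23C | intermediate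
18 | 6α-[(tert-butyldimethylsilyl)oxy]-1β-(pinacolatoboryl)eudesm-11-ene-4α,8α-diol | C=C(C)[C@H]1[C@H](O[Si](C)(C)C(C)(C)C)[C@@H]2[C@@](C)(C[C@@H]1O)[C@H](B3OC(C)(C)C(C)(C)O3)CC[C@@]2(C)O | intermediate
19 | 8α-acetoxy-6α-[(tert-butyldimethylsilyl)oxy]-1β-(pinacolatoboryl)eudesm-11-en-4α-ol | C=C(C)[C@H]1[C@H](O[Si](C)(C)C(C)(C)C)[C@@H]2[C@@](C)(C[C@@H]1OC(C)=O)[C@H](B3OC(C)(C)C(C)(C)O3)CC[C@@]2(C)O | intermediate
20 | 8α-acetoxy-6α-[(tert-butyldimethylsilyl)oxy]eudesm-11-ene-1β,4α-diol | C=C(C)[C@H]1[C@H](O[Si](C)(C)C(C)(C)C)[C@@H]2[C@@](C)(C[C@@H]1OC(C)=O)[C@H](O)CC[C@@]2(C)O | intermediate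
21 | 8α-acetoxy-6α-[(tert-butyldimethylsilyl)oxy]eudesm-11(13)-ene-1β,4α,12-triol | C=C(CO)[C@H]1[C@H](O[Si](C)(C)C(C)(C)C)[C@@H]2[C@@](C)(C[C@@H]1OC(C)=O)[C@H](O)CC[C@@]2(C)O | intermediate
22 | 8α-acetoxy-6α-[(tert-butyldimethylsilyl)oxy]-1β,4α-dihydroxyeudesm-11(13)-en-12-al | C=C(C=O)[C@H]1[C@H](O[Si](C)(C)C(C)(C)C)[C@@H]2[C@@](C)(C[C@@H]1OC(C)=O)[C@H](O)CC[C@@]2(C)O | intermediate
23 | methyl 8α-acetoxy-6α-[(tert-butyldimethylsilyl)oxy]-1β,4α-dihydroxyeudesm-11(13)-en-12-oate | C=C(C(=O)OC)[C@H]1[C@H](O[Si](C)(C)C(C)(C)C)[C@@H]2[C@@](C)(C[C@@H]1OC(C)=O)[C@H](O)CC[C@@]2(C)O | intermediate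
24 | methyl 8α-acetoxy-1β,4α,6α-trihydroxyeudesm-11(13)-en-12-oate (CNP0272656.1) | C=C(C(=O)OC)[C@H]1[C@H](O)[C@@H]2[C@@](C)(C[C@@H]1OC(C)=O)[C@H](O)CC[C@@]2(C)O | target

Total step count: 17. Longest linear sequence: 16 steps (steps 1, 2 and 4–17).

Steps most likely to fail

Step 10.
- **Risk:** The trisubstituted, only weakly activated dienophile may react too slowly. At 180 °C control over the ring fusion could then erode, and the [3,3] shift of the 3-silyloxy-1,5-diene unit C4=C5–C6–C7–C11=C13 could compete.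
- **Fallback (from 15, back to 16):** Raise the electrophilicity of boron instead of the temperature. KHF2 in MeOH/H2O should convert 15 into potassium alkenyltrifluoroborate F1. Excess Me3SiCl in CH2Cl2/MeCN strips fluoride and caps the 8-hydroxyl to give 8-O-trimethylsilyl alkenyldifluoroborane F2, a member of the known, far more reactive dihaloborane class of dienophiles. F2 should cyclise near room temperature to decalin difluoroborane F3. Pinacol and Et3N followed by a methanolic work-up return 16.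

Step 12.
- **Risk:** Hydride has to reach C3 along an equatorial trajectory against the trans-diaxial preference of the rigid decalin. Opening may therefore be sluggish, and forcing conditions may degrade the boronate.
- **Fallback (from 17, back to 18):** Replace hydride by a soft nucleophile plus a radical reduction. PhSeNa (from PhSeSePh and NaBH4, EtOH, reflux) should open the epoxide at C3 to 3β-phenylselanyl-4α-ol F4 without touching boron. Bu3SnH and AIBN in toluene at 80 °C then remove selenium in a radical chain and give 18.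

Step 17.
- **Risk:** Cleavage of the very hindered 6-silyl ether may need forcing acid. The liberated 6-hydroxyl could then lactonise onto the neighbouring acrylate ester.
- **Fallback (from 21, back to 24):** Unmask O6 while C12 is an unreactive carboxylate, and form the ester last. TEMPO, NaClO2 and catalytic NaOCl in buffered MeCN should oxidise 21 to silyl-protected 12-oic acid F5. TBAF in THF removes the silyl group to give 6-hydroxy acid F6, which is kept as its tetrabutylammonium carboxylate and never acidified. MeI in DMF then alkylates the carboxylate to give 24.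

Further compounds
F1 | step 10 | potassium alkenyltrifluoroborate derived from 15 | C=C/C(C)=C/[C@@H](O[Si](C)(C)C(C)(C)C)[C@H](C(C)=C)[C@@H](O)C/C(C)=C/[B-](F)(F)F.[K+]
F2 | step 10 | 8-O-trimethylsilyl alkenyldifluoroborane | C=C/C(C)=C/[C@@H](O[Si](C)(C)C(C)(C)C)[C@H](C(C)=C)[C@@H](O[Si](C)(C)C)C/C(C)=C/B(F)F
F3 | step 10 | 1β-(difluoroboryl)-6α-[(tert-butyldimethylsilyl)oxy]-8α-[(trimethylsilyl)oxy]eudesma-3,11-diene | C=C(C)[C@H]1[C@H](O[Si](C)(C)C(C)(C)C)[C@@H]2[C@@](C)(C[C@@H]1O[Si](C)(C)C)[C@H](B(F)F)CC=C2C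
F4 | step 12 | 3β-(phenylselanyl)-6α-[(tert-butyldimethylsilyl)oxy]-1β-(pinacolatoboryl)eudesm-11-ene-4α,8α-diol | C=C(C)[C@H]1[C@H](O[Si](C)(C)C(C)(C)C)[C@@H]2[C@@](C)(C[C@@H]1O)[C@H](B3OC(C)(C)C(C)(C)O3)C[C@H]([Se]c3ccccc3)[C@@]2(C)O
F5 | step 17 | 8α-acetoxy-6α-[(tert-butyldimethylsilyl)oxy]-1β,4α-dihydroxyeudesm-11(13)-en-12-oic acid | C=C(C(=O)O)[C@H]1[C@H](O[Si](C)(C)C(C)(C)C)[C@@H]2[C@@](C)(C[C@@H]1OC(C)=O)[C@H](O)CC[C@@]2(C)O
F6 | step 17 | 8α-acetoxy-1β,4α,6α-trihydroxyeudesm-11(13)-en-12-oic acid | C=C(C(=O)O)[C@H]1[C@H](O)[C@@H]2[C@@](C)(C[C@@H]1OC(C)=O)[C@H](O)CC[C@@]2(C)O
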